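**Retrosynthetic overview**

- Feature: in coumarin B the benzene carbon C8, which is bonded to cyclohexene C6, lies between C8a–O1 and C7–OMe, with C5–OMe para. A vinylketene–siloxyalkyne benzannulation delivers exactly this 1,3,5-trioxygenated ring (cyclohexene locants: C1 quaternary, C2/C3 CH2, C4(Me)=C5, C6 CH).
- Z-alkene ⇒ alkyne (semi-hydrogenation) ⇒ Sonogashira coupling of a C1-ethynyl group with 8-iodo-5,7-dimethoxycoumarin, so coumarin A enters whole.
- Pyranone of coumarin B ⇒ ortho-formylation and Wittig lactonisation of a phenol; benzene ring of coumarin B ⇒ siloxyalkyne on C6 + 3-methoxycyclobutenone.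
- Cyclohexene with both stereocentres ⇒ Ireland–Claisen contraction of an (R)-linalool-derived 6-alkenyl δ-lactone (boat transition state, chirality transfer); C1–CO2H becomes the Me3Si-alkyne, C6–CO2Me the siloxyalkyne.
- Ring order: cyclohexene (step 7), benzene ring of coumarin B (step 13), pyranone of coumarin B (step 15).

Key step: step 13

Remark 1: ozonolysis of linalool stops at a five-membered lactol, so the six-membered lactone needed for a six-membered carbocycle is reached by one-carbon homologation (step 2) and α-methylation (step 5).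
Remark 2 (assumption): iodination of 5,7-dimethoxycoumarin is taken to occur at C8, as it does in 5,7-dialkoxychromones and flavones.

**Route**

Step 1
Reactants: 1 (R)-linalool
Product: 3 (5R)-5-methyl-5-vinyltetrahydrofuran-2-ol (both anomers), via hydroxy aldehyde 2 (not isolated)
Conditions: O3 (1.0 equiv, Sudan Red 7B end point), CH2Cl2–MeOH, −78 °C; Me2S, −78 °C → rt
Reagents that add atoms: ozone, [O-][O+]=O
Why: Chemoselective ozonolysis, since ozone should attack the trisubstituted alkene far faster than the vinyl group; the tertiary alcohol closes onto aldehyde 2 to the lactol and the carbinol stereocentre is untouched.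

Step 2
Reactants: 3 (5R)-5-methyl-5-vinyltetrahydrofuran-2-ol
Product: 5 (3R)-7-methoxy-3-methylhepta-1,6-dien-3-ol (E/Z mixture), via open-chain potassium alkoxide 4 (not isolated)
Conditions: Ph3P(CH2OMe)Cl (2.5 equiv), KOtBu (3.5 equiv), THF, 0 °C; then 3, 0 °C → rt; H2O
Reagents that add atoms: (methoxymethyl)triphenylphosphonium chloride, COC[P+](c1ccccc1)(c1ccccc1)c1ccccc1.[Cl-]
Why: Wittig olefination with the methoxymethylene ylide, the standard one-carbon homologation of a lactol, in which the extra equivalent of base deprotonates the lactol, the ring-opened alkoxide 4 presents the free aldehyde to the ylide and aqueous work-up protonates the tertiary alkoxide.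

Step 3
Reactants: 5 (3R)-7-methoxy-3-methylhepta-1,6-dien-3-ol
Product: 7 (6R)-6-methyl-6-vinyltetrahydro-2H-pyran-2-ol (both anomers), via hydroxy aldehyde 6 (not isolated)
Conditions: 1 M HCl, THF, 0 °C → rt
Reagents that add atoms: water, O
Why: Acid-catalysed enol ether hydrolysis gives δ-hydroxy aldehyde 6, which closes to the six-membered lactol; dilute acid at low temperature should leave the tertiary allylic alcohol intact.

Step 4
Reactants: 7 (6R)-6-methyl-6-vinyltetrahydro-2H-pyran-2-ol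
Product: 8 (6R)-6-methyl-6-vinyltetrahydro-2H-pyran-2-one
Conditions: PhI(OAc)2 (1.2 equiv), TEMPO (10 mol %), CH2Cl2, rt
Reagents that add atoms: none
Why: TEMPO/PhI(OAc)2 oxidation of a lactol to the lactone under neutral, chromium-free conditions that cannot ionise or transpose the tertiary allylic C–O bond.

Step 5
Reactants: 8 (6R)-6-methyl-6-vinyltetrahydro-2H-pyran-2-one
Product: 10 (6R)-3,6-dimethyl-6-vinyltetrahydro-2H-pyran-2-one (C3 epimers), via lithium enolate 9 (not isolated)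
Conditions: LiN(iPr)2 (1.05 equiv), THF, −78 °C; MeI, −78 → −20 °C
Reagents that add atoms: iodomethane, CI
Why: Lactone enolate alkylation; the new C3 centre forms as a mixture, which is irrelevant because this carbon becomes sp2 in step 7.

Step 6
Reactants: 10 (6R)-3,6-dimethyl-6-vinyltetrahydro-2H-pyran-2-one; 11 methyl acrylate (5 equiv)
Product: 12 methyl (E)-3-[(2R)-2,5-dimethyl-6-oxotetrahydro-2H-pyran-2-yl]prop-2-enoate
Conditions: second-generation Hoveyda–Grubbs catalyst RuCl2(=CH-C6H4-2-OiPr)(H2IMes) (5 mol %), CH2Cl2, 40 °C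
Reagents that add atoms: none
Why: Olefin cross-metathesis of the hindered vinyl group with excess electron-poor acrylate should give the E-enoate, because neither partner homodimerises readily.

Step 7
Reactants: 12 methyl (E)-3-[(2R)-2,5-dimethyl-6-oxotetrahydro-2H-pyran-2-yl]prop-2-enoate
Product: 15 (1S,2R)-2-(methoxycarbonyl)-1,4-dimethylcyclohex-3-ene-1-carboxylic acid (CO2H cis to CO2Me), via silyl ketene acetal 13 (not isolated), via trimethylsilyl ester 14 (not isolated)
Conditions: LiN(SiMe3)2 (1.3 equiv), Me3SiCl–Et3N (internal quench), THF, −78 °C; then PhMe, 100 °C; 1 M HCl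
Reagents that add atoms: none
Why: Ireland–Claisen ring contraction of a 6-alkenyl δ-lactone silyl ketene acetal, in which the two-carbon tether enforces a boat transition state, so the (R)-carbinol centre is transferred to C1 and C6 and the E-alkene places CO2Me cis to the new carboxyl group; the internal Me3SiCl quench should trap the enolate before it can add to the enoate.

Step 8
Reactants: 15 (1S,2R)-2-(methoxycarbonyl)-1,4-dimethylcyclohex-3-ene-1-carboxylic acid
Product: 17 methyl (1R,6S)-6-formyl-3,6-dimethylcyclohex-2-ene-1-carboxylate, via acid chloride 16 (not isolated)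
Conditions: (COCl)2, DMF (cat.), CH2Cl2, 0 °C → rt; then LiAlH(OtBu)3 (1.05 equiv), THF, −78 °C
Reagents that add atoms: none
Why: Acid chloride formation and reduction with the bulky hydride LiAlH(OtBu)3 should stop at the aldehyde and leave the methyl ester and the alkene untouched.

Step 9
Reactants: 17 methyl (1R,6S)-6-formyl-3,6-dimethylcyclohex-2-ene-1-carboxylate
Product: 18 methyl (1R,6S)-6-ethynyl-3,6-dimethylcyclohex-2-ene-1-carboxylate
Conditions: dimethyl (1-diazo-2-oxopropyl)phosphonate (1.3 equiv), K2CO3 (2 equiv), MeOH, 0 °C → rt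
Reagents that add atoms: dimethyl (1-diazo-2-oxopropyl)phosphonate, COP(=O)(OC)C(=[N+]=[N-])C(C)=O
Why: Ohira–Bestmann (Seyferth–Gilbert) homologation of a non-enolisable aldehyde; K2CO3/MeOH at 0 °C is mild enough that the hindered C–H α to the ester should not exchange.

Step 10
Reactants: 18 methyl (1R,6S)-6-ethynyl-3,6-dimethylcyclohex-2-ene-1-carboxylate
Product: 19 methyl (1R,6S)-3,6-dimethyl-6-[(trimethylsilyl)ethynyl]cyclohex-2-ene-1-carboxylate
Conditions: Zn(OTf)2 (10 mol %), Et3N (1.5 equiv), Me3SiOTf (1.5 equiv), CH2Cl2, rt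
Reagents that add atoms: trimethylsilyl trifluoromethanesulfonate, C[Si](C)(C)OS(=O)(=O)C(F)(F)F
Why: Zinc-catalysed C-silylation of the terminal alkyne through a zinc acetylide under amine-base conditions, chosen because a lithium base would enolise or attack the ester.

Step 11
Reactants: 19 methyl (1R,6S)-3,6-dimethyl-6-[(trimethylsilyl)ethynyl]cyclohex-2-ene-1-carboxylate
Product: 23 triisopropyl({[(1R,6S)-3,6-dimethyl-6-[(trimethylsilyl)ethynyl]cyclohex-2-en-1-yl]ethynyl}oxy)silane (the two alkynes cis), via tetrahedral adduct 20 (not isolated), via dibromo enolate 21 (not isolated), via lithium ynolate 22 (not isolated)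
Conditions: 2,2,6,6-tetramethylpiperidine, n-BuLi, THF, 0 °C; CH2Br2, −78 °C; then 19; LiN(SiMe3)2; n-BuLi (excess), −78 → 0 °C; iPr3SiCl, −78 °C → rt
Reagents that add atoms: dibromomethane, BrCBr; chlorotriisopropylsilane, CC(C)[Si](Cl)(C(C)C)C(C)C
Why: Kowalski ynolate synthesis, in which LiCHBr2 adds to the ester, Br–Li exchange on enolate 21 triggers a 1,2-shift of the ring carbon with retention to ynolate 22, and the bulky silyl chloride silylates at oxygen; the Me3Si-alkyne has no acidic proton to consume base.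

Step 12
Reactants: 24 3-ethoxycyclobut-2-en-1-one
Product: 25 3-methoxycyclobut-2-en-1-one
Conditions: MeOH (solvent), p-TsOH·H2O (5 mol %), rt; NaHCO3; distillation
Reagents that add atoms: methanol, CO
Why: Acid-catalysed transetherification of a vinylogous ester (addition–elimination at C3), driven by methanol as solvent.

Step 13
Reactants: 23 triisopropyl({[(1R,6S)-3,6-dimethyl-6-[(trimethylsilyl)ethynyl]cyclohex-2-en-1-yl]ethynyl}oxy)silane; 25 3-methoxycyclobut-2-en-1-one (1.5 equiv)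
Product: 30 2-[(1R,6S)-3,6-dimethyl-6-[(trimethylsilyl)ethynyl]cyclohex-2-en-1-yl]-5-methoxy-3-[(triisopropylsilyl)oxy]phenol, via vinylketene 26 (not isolated), via cyclobutenone adduct 27 (not isolated), via dienylketene 28 (not isolated), via cyclohexadienone 29 (not isolated)
Conditions: PhMe, 80 → 110 °C, sealed tube, Ar
Reagents that add atoms: none
Why: Heating opens 25 (4π) to vinylketene 26, whose ketene C=C adds the siloxyalkyne in a [2+2] to give cyclobutenone 27; a second 4π opening gives dienylketene 28, thermal 6π electrocyclisation (disrotatory) closes the six-membered ring between the ketene carbon and the terminal CH2 to give dienone 29, and tautomerisation gives phenol 30. The closest known reaction is the Danheiser benzannulation of cyclobutenones with siloxyalkynes to resorcinol monosilyl ethers; the 3-methoxy group only places a donor on the vinyl terminus of the ketene, is expected to be tolerated, and ends para to the new aryl–C6 bond. No stereocentre is created: C1 and C6 of the cyclohexene are spectators and the transient sp3 centre of 27 is lost. The step needs only the regiochemistry of the ketene–alkyne cycloaddition, which the oxygen-polarised triple bond secures (the nucleophilic carbon bearing C6 bonds to the ketene carbonyl carbon), so that the free OH (future O1) and OSi(iPr)3 (future O7) flank the carbon bonded to C6 with OMe para. The unactivated Me3Si-alkyne and the trisubstituted alkene should not compete for the ketene.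

Step 14
Reactants: 30 2-[(1R,6S)-3,6-dimethyl-6-[(trimethylsilyl)ethynyl]cyclohex-2-en-1-yl]-5-methoxy-3-[(triisopropylsilyl)oxy]phenol
Product: 31 3-[(1R,6S)-3,6-dimethyl-6-[(trimethylsilyl)ethynyl]cyclohex-2-en-1-yl]-2-hydroxy-6-methoxy-4-[(triisopropylsilyl)oxy]benzaldehyde
Conditions: MgCl2 (2 equiv), Et3N (4 equiv), (CH2O)n (6 equiv), THF, reflux; 1 M HCl
Reagents that add atoms: paraformaldehyde (as formaldehyde), C=O
Why: Casnati–Skattebøl ortho-formylation, in which the magnesium phenoxide delivers formaldehyde only to the single free ortho position (between OH and OMe) and a second formaldehyde accepts hydride.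

Step 15
Reactants: 31 3-[(1R,6S)-3,6-dimethyl-6-[(trimethylsilyl)ethynyl]cyclohex-2-en-1-yl]-2-hydroxy-6-methoxy-4-[(triisopropylsilyl)oxy]benzaldehyde
Product: 33 8-[(1R,6S)-3,6-dimethyl-6-[(trimethylsilyl)ethynyl]cyclohex-2-en-1-yl]-5-methoxy-7-[(triisopropylsilyl)oxy]-2H-chromen-2-one, via Z-cinnamate 32 (not isolated)
Conditions: Ph3P=CHCO2Et (1.5 equiv), PhNEt2, reflux
Reagents that add atoms: ethyl (triphenylphosphoranylidene)acetate, CCOC(=O)C=P(c1ccccc1)(c1ccccc1)c1ccccc1
Why: Wittig olefination of the salicylaldehyde and thermal lactonisation of the cinnamate (E/Z equilibration at reflux), the standard access to 5,7-dioxygenated coumarins from 2-hydroxy-4,6-dialkoxybenzaldehydes; only the OH ortho to the aldehyde can lactonise, which fixes O1 next to C8.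

Step 16
Reactants: 33 8-[(1R,6S)-3,6-dimethyl-6-[(trimethylsilyl)ethynyl]cyclohex-2-en-1-yl]-5-methoxy-7-[(triisopropylsilyl)oxy]-2H-chromen-2-one
Product: 34 8-[(1R,6S)-6-ethynyl-3,6-dimethylcyclohex-2-en-1-yl]-7-hydroxy-5-methoxy-2H-chromen-2-one
Conditions: Bu4NF (2.5 equiv), THF, 0 °C → rt; aq. NH4Cl
Reagents that add atoms: none
Why: Fluoride should cleave the aryl O–Si and the alkynyl C–Si bonds in one operation, and the coumarin lactone is stable to these conditions.

Step 17
Reactants: 34 8-[(1R,6S)-6-ethynyl-3,6-dimethylcyclohex-2-en-1-yl]-7-hydroxy-5-methoxy-2H-chromen-2-one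
Product: 35 8-[(1R,6S)-6-ethynyl-3,6-dimethylcyclohex-2-en-1-yl]-5,7-dimethoxy-2H-chromen-2-one
Conditions: MeI (3 equiv), K2CO3 (2 equiv), acetone, 50 °C
Reagents that add atoms: iodomethane, CI
Why: Williamson O-methylation of the phenol; K2CO3 does not deprotonate the terminal alkyne.

Step 18
Reactants: 36 5,7-dimethoxycoumarin
Product: 37 8-iodo-5,7-dimethoxy-2H-chromen-2-one
Conditions: N-iodosuccinimide (1.05 equiv), CF3CO2H (0.3 equiv), MeCN, 0 °C → rt
Reagents that add atoms: N-iodosuccinimide, O=C1CCC(=O)N1I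
Why: Electrophilic aromatic iodination, expected at C8 (para to 5-OMe, ortho to 7-OMe) by analogy with 5,7-dialkoxychromones.

Step 19
Reactants: 35 8-[(1R,6S)-6-ethynyl-3,6-dimethylcyclohex-2-en-1-yl]-5,7-dimethoxy-2H-chromen-2-one; 37 8-iodo-5,7-dimethoxy-2H-chromen-2-one
Product: 38 8-{[(1S,2R)-2-(5,7-dimethoxy-2-oxo-2H-chromen-8-yl)-1,4-dimethylcyclohex-3-en-1-yl]ethynyl}-5,7-dimethoxy-2H-chromen-2-one
Conditions: Pd(PPh3)2Cl2 (5 mol %), CuI (10 mol %), Et3N–DMF, 60 °C, degassed
Reagents that add atoms: none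
Why: Sonogashira coupling of a terminal alkyne with an aryl iodide; the iodide compensates for the electron-rich, doubly ortho-substituted arene, and an alkyne on a quaternary carbon cannot isomerise.

Step 20
Reactants: 38 8-{[(1S,2R)-2-(5,7-dimethoxy-2-oxo-2H-chromen-8-yl)-1,4-dimethylcyclohex-3-en-1-yl]ethynyl}-5,7-dimethoxy-2H-chromen-2-one
Product: 39 8-[(1R,6R)-6-[(Z)-2-(5,7-dimethoxy-2-oxo-2H-chromen-8-yl)ethenyl]-3,6-dimethylcyclohex-2-en-1-yl]-5,7-dimethoxy-2H-chromen-2-one (target)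
Conditions: H2 (1 atm), Pd/CaCO3 poisoned with Pb(OAc)2, quinoline, EtOAc, rt
Reagents that add atoms: none
Why: Syn semi-hydrogenation of the disubstituted alkyne over lead-poisoned palladium should give the Z-alkene and leave the coumarin C3=C4 bonds and the trisubstituted ring alkene untouched.

**Compound list**

1 | (R)-linalool, (3R)-3,7-dimethylocta-1,6-dien-3-ol | C=C[C@](C)(O)CCC=C(C)C | starting material
2 | (4R)-4-hydroxy-4-methylhex-5-enal | C=C[C@](C)(O)CCC=O | intermediate
3 | (5R)-5-methyl-5-vinyltetrahydrofuran-2-ol | C=C[C@@]1(C)CCC(O)O1 | intermediate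
4 | potassium (3R)-3-methyl-6-oxohex-1-en-3-olate (ring-opened alkoxide of 3) | C=C[C@](C)(O[K])CCC=O | intermediate
5 | (3R)-7-methoxy-3-methylhepta-1,6-dien-3-ol (E/Z) | C=C[C@](C)(O)CCC=COC | intermediate
6 | (5R)-5-hydroxy-5-methylhept-6-enal | C=C[C@](C)(O)CCCC=O | intermediate
7 | (6R)-6-methyl-6-vinyltetrahydro-2H-pyran-2-ol | C=C[C@@]1(C)CCCC(O)O1 | intermediate
8 | (6R)-6-methyl-6-vinyltetrahydro-2H-pyran-2-one | C=C[C@@]1(C)CCCC(=O)O1 | intermediate
9 | lithium enolate of 8 | C=C[C@@]1(C)CCC=C(O[Li])O1 | intermediate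
10 | (6R)-3,6-dimethyl-6-vinyltetrahydro-2H-pyran-2-one (C3 epimers) | C=C[C@@]1(C)CCC(C)C(=O)O1 | intermediate
11 | methyl acrylate | C=CC(=O)OC | starting material
12 | methyl (E)-3-[(2R)-2,5-dimethyl-6-oxotetrahydro-2H-pyran-2-yl]prop-2-enoate | COC(=O)/C=C/[C@@]1(C)CCC(C)C(=O)O1 | intermediate
13 | methyl (E)-3-[(2R)-2,5-dimethyl-6-[(trimethylsilyl)oxy]-3,4-dihydro-2H-pyran-2-yl]prop-2-enoate | COC(=O)/C=C/[C@@]1(C)CCC(C)=C(O[Si](C)(C)C)O1 | intermediate
14 | trimethylsilyl (1S,2R)-2-(methoxycarbonyl)-1,4-dimethylcyclohex-3-ene-1-carboxylate | C[Si](C)(C)OC(=O)[C@@]1(C)CCC(C)=C[C@H]1C(=O)OC | intermediate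
15 | (1S,2R)-2-(methoxycarbonyl)-1,4-dimethylcyclohex-3-ene-1-carboxylic acid | OC(=O)[C@@]1(C)CCC(C)=C[C@H]1C(=O)OC | intermediate
16 | methyl (1R,6S)-6-(chlorocarbonyl)-3,6-dimethylcyclohex-2-ene-1-carboxylate | ClC(=O)[C@@]1(C)CCC(C)=C[C@H]1C(=O)OC | intermediate
17 | methyl (1R,6S)-6-formyl-3,6-dimethylcyclohex-2-ene-1-carboxylate | O=C[C@@]1(C)CCC(C)=C[C@H]1C(=O)OC | intermediate
18 | methyl (1R,6S)-6-ethynyl-3,6-dimethylcyclohex-2-ene-1-carboxylate | C#C[C@@]1(C)CCC(C)=C[C@H]1C(=O)OC | intermediate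
19 | methyl (1R,6S)-3,6-dimethyl-6-[(trimethylsilyl)ethynyl]cyclohex-2-ene-1-carboxylate | C[Si](C)(C)C#C[C@@]1(C)CCC(C)=C[C@H]1C(=O)OC | intermediate
20 | lithium alkoxide of the LiCHBr2 adduct of 19 (2,2-dibromo-1-methoxy-1-cyclohexenylethanolate) | C[Si](C)(C)C#C[C@@]1(C)CCC(C)=C[C@H]1C(O[Li])(OC)C(Br)Br | intermediate
21 | lithium enolate of the dibromomethyl ketone (2,2-dibromo-1-cyclohexenylethenolate) | C[Si](C)(C)C#C[C@@]1(C)CCC(C)=C[C@H]1C(O[Li])=C(Br)Br | intermediate
22 | lithium ynolate, lithium 2-[(1R,6S)-3,6-dimethyl-6-[(trimethylsilyl)ethynyl]cyclohex-2-en-1-yl]ethynolate | C[Si](C)(C)C#C[C@@]1(C)CCC(C)=C[C@H]1C#CO[Li] | intermediate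
23 | triisopropyl({[(1R,6S)-3,6-dimethyl-6-[(trimethylsilyl)ethynyl]cyclohex-2-en-1-yl]ethynyl}oxy)silane | C[Si](C)(C)C#C[C@@]1(C)CCC(C)=C[C@H]1C#CO[Si](C(C)C)(C(C)C)C(C)C | intermediate
24 | 3-ethoxycyclobut-2-en-1-one | CCOC1=CC(=O)C1 | starting material
25 | 3-methoxycyclobut-2-en-1-one | COC1=CC(=O)C1 | intermediate
26 | 3-methoxybuta-1,3-dien-1-one (vinylketene) | C=C(OC)C=C=O | intermediate
27 | 2-[(1R,6S)-3,6-dimethyl-6-[(trimethylsilyl)ethynyl]cyclohex-2-en-1-yl]-4-(1-methoxyethenyl)-3-[(triisopropylsilyl)oxy]cyclobut-2-en-1-one (C4 epimers) | C[Si](C)(C)C#C[C@@]1(C)CCC(C)=C[C@H]1C1=C(O[Si](C(C)C)(C(C)C)C(C)C)C(C(=C)OC)C1=O | intermediate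
28 | 2-[(1R,6S)-3,6-dimethyl-6-[(trimethylsilyl)ethynyl]cyclohex-2-en-1-yl]-5-methoxy-3-[(triisopropylsilyl)oxy]hexa-1,3,5-trien-1-one (dienylketene) | C[Si](C)(C)C#C[C@@]1(C)CCC(C)=C[C@H]1C(=C=O)C(O[Si](C(C)C)(C(C)C)C(C)C)=CC(=C)OC | intermediate
29 | 2-[(1R,6S)-3,6-dimethyl-6-[(trimethylsilyl)ethynyl]cyclohex-2-en-1-yl]-5-methoxy-3-[(triisopropylsilyl)oxy]cyclohexa-2,4-dien-1-one | C[Si](C)(C)C#C[C@@]1(C)CCC(C)=C[C@H]1C1=C(O[Si](C(C)C)(C(C)C)C(C)C)C=C(OC)CC1=O | intermediate
30 | 2-[(1R,6S)-3,6-dimethyl-6-[(trimethylsilyl)ethynyl]cyclohex-2-en-1-yl]-5-methoxy-3-[(triisopropylsilyl)oxy]phenol | C[Si](C)(C)C#C[C@@]1(C)CCC(C)=C[C@H]1c1c(O)cc(OC)cc1O[Si](C(C)C)(C(C)C)C(C)C | intermediate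
31 | 3-[(1R,6S)-3,6-dimethyl-6-[(trimethylsilyl)ethynyl]cyclohex-2-en-1-yl]-2-hydroxy-6-methoxy-4-[(triisopropylsilyl)oxy]benzaldehyde | C[Si](C)(C)C#C[C@@]1(C)CCC(C)=C[C@H]1c1c(O)c(C=O)c(OC)cc1O[Si](C(C)C)(C(C)C)C(C)C | intermediate
32 | ethyl (Z)-3-{3-[(1R,6S)-3,6-dimethyl-6-[(trimethylsilyl)ethynyl]cyclohex-2-en-1-yl]-2-hydroxy-6-methoxy-4-[(triisopropylsilyl)oxy]phenyl}prop-2-enoate | C[Si](C)(C)C#C[C@@]1(C)CCC(C)=C[C@H]1c1c(O)c(/C=C\C(=O)OCC)c(OC)cc1O[Si](C(C)C)(C(C)C)C(C)C | intermediate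
33 | 8-[(1R,6S)-3,6-dimethyl-6-[(trimethylsilyl)ethynyl]cyclohex-2-en-1-yl]-5-methoxy-7-[(triisopropylsilyl)oxy]-2H-chromen-2-one | C[Si](C)(C)C#C[C@@]1(C)CCC(C)=C[C@H]1c1c(O[Si](C(C)C)(C(C)C)C(C)C)cc(OC)c2ccc(=O)oc12 | intermediate
34 | 8-[(1R,6S)-6-ethynyl-3,6-dimethylcyclohex-2-en-1-yl]-7-hydroxy-5-methoxy-2H-chromen-2-one | C#C[C@@]1(C)CCC(C)=C[C@H]1c1c(O)cc(OC)c2ccc(=O)oc12 | intermediate
35 | 8-[(1R,6S)-6-ethynyl-3,6-dimethylcyclohex-2-en-1-yl]-5,7-dimethoxy-2H-chromen-2-one | C#C[C@@]1(C)CCC(C)=C[C@H]1c1c(OC)cc(OC)c2ccc(=O)oc12 | intermediate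
36 | 5,7-dimethoxycoumarin | COc1cc(OC)c2ccc(=O)oc2c1 | starting material
37 | 8-iodo-5,7-dimethoxy-2H-chromen-2-one | COc1cc(OC)c2ccc(=O)oc2c1I | intermediate
38 | 8-{[(1S,2R)-2-(5,7-dimethoxy-2-oxo-2H-chromen-8-yl)-1,4-dimethylcyclohex-3-en-1-yl]ethynyl}-5,7-dimethoxy-2H-chromen-2-one | COc1cc(OC)c2ccc(=O)oc2c1C#C[C@@]1(C)CCC(C)=C[C@H]1c1c(OC)cc(OC)c2ccc(=O)oc12 | intermediate
39 | 8-[(1R,6R)-6-[(Z)-2-(5,7-dimethoxy-2-oxo-2H-chromen-8-yl)ethenyl]-3,6-dimethylcyclohex-2-en-1-yl]-5,7-dimethoxy-2H-chromen-2-one | COc1cc(OC)c2ccc(=O)oc2c1/C=C\[C@@]1(C)CCC(C)=C[C@H]1c1c(OC)cc(OC)c2ccc(=O)oc12 | target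

**Step count and risks**

Total: 20 steps. Longest linear sequence: 18 steps (steps 1–11, 13–17, 19, 20); steps 12 and 18 are one-step side branches.

Steps most likely to fail:

1. Step 13. The 4π opening of the vinylogous-ester cyclobutenone 25 may need temperatures at which siloxyalkyne 23 isomerises to a silylketene or phenol 30 is acylated by excess ketene. The fallback sets out from 23 and comes back at 30. The same vinylketene 26 is generated at 20 °C by 1,4-dehydrochlorination of (E)-3-methoxybut-2-enoyl chloride F1 (from commercial (E)-3-methoxybut-2-enoic acid and (COCl)2) with Et3N in PhMe in the presence of 23. The ketene–alkyne [2+2] then gives cyclobutenone 27 without any ring opening of 25, and brief heating at 80 °C converts 27 into 30.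

2. Step 11. Addition of LiCHBr2 to the hindered ester may be slow, so that deprotonation α to the ester (epimerisation, loss of material) competes. The fallback sets out from 19 and comes back at 23. iBu2AlH (CH2Cl2, −78 °C) gives (1R,6S)-3,6-dimethyl-6-[(trimethylsilyl)ethynyl]cyclohex-2-ene-1-carbaldehyde F2. Colvin homologation with Me3SiC(Li)N2 (THF, −78 → 0 °C) gives {[(1S,2S)-2-ethynyl-1,4-dimethylcyclohex-3-en-1-yl]ethynyl}trimethylsilane F3. Deprotonation with n-BuLi and oxidation of the lithium acetylide with LiOOtBu (from t-BuOOH and LiN(SiMe3)2, −78 → 0 °C) gives the same ynolate 22, which iPr3SiOTf silylates to 23.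

3. Step 7. The lactone enolate may add to the enoate (intramolecular Michael addition), or the amide base may attack the enoate before O-silylation. The fallback sets out from 10 and comes back at 18; its alkene carries no acceptor. Cross-metathesis of 10 with (allyloxy)(tert-butyl)dimethylsilane (same ruthenium catalyst) gives (6R)-6-[(E)-3-[(tert-butyldimethylsilyl)oxy]prop-1-en-1-yl]-3,6-dimethyltetrahydro-2H-pyran-2-one F4. The same Ireland–Claisen contraction gives (1S,2R)-2-{[(tert-butyldimethylsilyl)oxy]methyl}-1,4-dimethylcyclohex-3-ene-1-carboxylic acid F5. Aqueous HCl/THF removes the silyl group, and the cis γ-hydroxy acid closes to (3aR,7aS)-5,7a-dimethyl-3a,6,7,7a-tetrahydro-2-benzofuran-1(3H)-one F6. iBu2AlH (−78 °C) gives (3aR,7aS)-5,7a-dimethyl-1,3,3a,6,7,7a-hexahydro-2-benzofuran-1-ol F7. Ohira–Bestmann homologation of the lactol gives [(1R,6S)-6-ethynyl-3,6-dimethylcyclohex-2-en-1-yl]methanol F8. Dess–Martin periodinane followed by NaClO2/NaH2PO4/2-methylbut-2-ene gives (1R,6S)-6-ethynyl-3,6-dimethylcyclohex-2-ene-1-carboxylic acid F9, and Me3SiCHN2/MeOH gives ester 18.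

Further compounds
F1 | step 13 | (E)-3-methoxybut-2-enoyl chloride | CO/C(C)=C/C(Cl)=O
F2 | step 11 | (1R,6S)-3,6-dimethyl-6-[(trimethylsilyl)ethynyl]cyclohex-2-ene-1-carbaldehyde | C[Si](C)(C)C#C[C@@]1(C)CCC(C)=C[C@H]1C=O
F3 | step 11 | {[(1S,2S)-2-ethynyl-1,4-dimethylcyclohex-3-en-1-yl]ethynyl}trimethylsilane | C[Si](C)(C)C#C[C@@]1(C)CCC(C)=C[C@H]1C#C
F4 | step 7 | (6R)-6-[(E)-3-[(tert-butyldimethylsilyl)oxy]prop-1-en-1-yl]-3,6-dimethyltetrahydro-2H-pyran-2-one | CC(C)(C)[Si](C)(C)OC/C=C/[C@@]1(C)CCC(C)C(=O)O1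
F5 | step 7 | (1S,2R)-2-{[(tert-butyldimethylsilyl)oxy]methyl}-1,4-dimethylcyclohex-3-ene-1-carboxylic acid | OC(=O)[C@@]1(C)CCC(C)=C[C@H]1CO[Si](C)(C)C(C)(C)C
F6 | step 7 | (3aR,7aS)-5,7a-dimethyl-3a,6,7,7a-tetrahydro-2-benzofuran-1(3H)-one | O=C2[C@@]1(C)CCC(C)=C[C@H]1CO2
F7 | step 7 | (3aR,7aS)-5,7a-dimethyl-1,3,3a,6,7,7a-hexahydro-2-benzofuran-1-ol | OC2[C@@]1(C)CCC(C)=C[C@H]1CO2
F8 | step 7 | [(1R,6S)-6-ethynyl-3,6-dimethylcyclohex-2-en-1-yl]methanol | C#C[C@@]1(C)CCC(C)=C[C@H]1CO
F9 | step 7 | (1R,6S)-6-ethynyl-3,6-dimethylcyclohex-2-ene-1-carboxylic acid | C#C[C@@]1(C)CCC(C)=C[C@H]1C(=O)O
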